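**Retrosynthetic overview**

1. Target ⇒ its hexasilyl derivative (four aryl silyl ethers, one silyl ester); global desilylation is the last step.
2. Aryl–vinyl bond at C7 ⇒ Mizoroki–Heck coupling of a 7-iodo-3-benzylidene-1,4-benzodioxin-2-one with the O-acryloyl derivative of (R)-danshensu; the only stereocentre is bought and never touched.
3. Exocyclic (Z)-benzylidene ⇒ aldol condensation of 7-iodo-1,4-benzodioxin-2(3H)-one with bis-silylated protocatechualdehyde; the iodine ⇒ electrophilic iodination para to the ring ether oxygen.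
4. 1,4-Dioxin-2-one ring ⇒ [4+2] hetero-Diels–Alder of o-benzoquinone with ethoxyacetylene, then hydration of the cyclic ketene acetal. The symmetric quinone is used deliberately: the acrylate-bearing quinone would place the acyl oxygen para to the acrylate, the wrong regioisomer.
5. Ring order: the dioxinone ring is the only ring made (first step); the three benzene rings come from catechol, protocatechualdehyde and danshensu.

Assumption: sodium (R)-danshensu (salvianic acid A sodium salt), 3,4-bis(tert-butyldimethylsilyloxy)benzaldehyde and ethoxyacetylene (hexane solution) are bought.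

**Route**

Step 1
Reactants: 1 catechol; 2 ethoxyacetylene
Product: 5 1,4-benzodioxin-2(3H)-one, via o-benzoquinone 3 (not isolated), via 2-ethoxy-1,4-benzodioxin 4 (not isolated)
Conditions: NaIO4, H2O/CH2Cl2, 0 °C; organic layer dried (Na2SO4); 2, CH2Cl2, −30 °C → rt; then 1 M HCl, THF, rt; TsOH (cat.), PhMe, 80 °C
Reagents that add atoms: water, O
Why: o-Benzoquinone is an electron-poor O=C–C=O heterodiene and the ynol ether an electron-rich 2π partner, so an inverse-electron-demand hetero-Diels–Alder [4+2] cycloaddition closes the 1,4-dioxin ring (the quinone is symmetric, so only one regioisomer can form) and acid hydration of the cyclic ketene acetal with loss of ethanol gives the lactone; no stereocentre is formed.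

Step 2
Reactants: 5 1,4-benzodioxin-2(3H)-one
Product: 6 7-iodo-1,4-benzodioxin-2(3H)-one
Conditions: NIS, CF3CO2H, MeCN, 0 °C → rt
Reagents that add atoms: N-iodosuccinimide, O=C1CCC(=O)N1I
Why: Electrophilic aromatic iodination goes para to the alkyl ether oxygen O4, a much stronger donor than the acyloxy oxygen O1 (the guaiacol acetate pattern), which puts iodine at C7.

Step 3
Reactants: 6 7-iodo-1,4-benzodioxin-2(3H)-one; 7 3,4-bis(tert-butyldimethylsilyloxy)benzaldehyde
Product: 11 (Z)-3-[3,4-bis(tert-butyldimethylsilyloxy)benzylidene]-7-iodo-1,4-benzodioxin-2(3H)-one, via lithium enolate 8 (not isolated), via lithium aldolate 9 (not isolated), via aldol acetate 10 (not isolated)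
Conditions: LiN(SiMe3)2, THF, −78 °C (6 added to the base); 7, −78 °C; Ac2O, −78 → 0 °C; DBU, rt
Reagents that add atoms: none
Why: Aldol condensation: the lithium enolate adds to the non-enolisable aldehyde, the aldolate is trapped cold as its acetate, and DBU-induced E1cB elimination gives the conjugated arylidene lactone with the aryl group anti to the lactone carbonyl (Z), the thermodynamically preferred geometry.

Step 4
Reactants: 12 sodium (R)-3-(3,4-dihydroxyphenyl)-2-hydroxypropanoate (sodium danshensu)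
Product: 13 triisopropylsilyl (R)-3-[3,4-bis(triisopropylsilyloxy)phenyl]-2-hydroxypropanoate
Conditions: iPr3SiCl (3.2 equiv), imidazole, DMF, 0 °C → rt
Reagents that add atoms: triisopropylsilyl chloride, CC(C)[Si](Cl)(C(C)C)C(C)C
Why: Silylation of the carboxylate and the two phenols with the bulky chlorosilane leaves the hindered secondary α-hydroxyl free, and the bought (R) stereocentre is not involved.

Step 5
Reactants: 13 triisopropylsilyl (R)-3-[3,4-bis(triisopropylsilyloxy)phenyl]-2-hydroxypropanoate; 14 acryloyl chloride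
Product: 15 triisopropylsilyl (R)-2-(acryloyloxy)-3-[3,4-bis(triisopropylsilyloxy)phenyl]propanoate
Conditions: Et3N, DMAP (cat.), CH2Cl2, −20 → 0 °C
Reagents that add atoms: none
Why: DMAP-catalysed O-acylation of the secondary alcohol by the acid chloride proceeds with retention because no bond to the stereocentre is broken.

Step 6
Reactants: 11 (Z)-3-[3,4-bis(tert-butyldimethylsilyloxy)benzylidene]-7-iodo-1,4-benzodioxin-2(3H)-one; 15 triisopropylsilyl (R)-2-(acryloyloxy)-3-[3,4-bis(triisopropylsilyloxy)phenyl]propanoate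
Product: 16 hexasilyl-protected target (E-acrylate at C7 of the Z-benzylidene lactone, R ester)
Conditions: Pd(OAc)2 (5 mol %), P(o-tol)3 (10 mol %), Et3N, MeCN, 70 °C
Reagents that add atoms: none
Why: Mizoroki–Heck reaction: oxidative addition of the aryl iodide to zerovalent palladium, syn-carbopalladation of the acrylate and syn-β-hydride elimination give the (E)-cinnamate, while the silyl groups, the lactone and the stereocentre tolerate Et3N at 70 °C.

Step 7
Reactants: 16 hexasilyl-protected target
Product: 17 target, (R)-3-(3,4-dihydroxyphenyl)-2-{[(E)-3-{(Z)-3-(3,4-dihydroxybenzylidene)-2-oxo-2,3-dihydro-1,4-benzodioxin-7-yl}acryloyl]oxy}propanoic acid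
Conditions: HF·pyridine, THF/pyridine, 0 °C → rt
Reagents that add atoms: none
Why: Fluoride-driven cleavage of the four aryl silyl ethers and the silyl ester (Si–F bond formation) under mildly acidic, non-nucleophilic conditions leaves the aryl lactone, both alkenes and the stereocentre untouched.

**Compound list**

1 | catechol | Oc1ccccc1O | starting material
2 | ethoxyacetylene (ethyl ethynyl ether) | C#COCC | starting material
3 | o-benzoquinone | O=C1C=CC=CC1=O | intermediate
4 | 2-ethoxy-1,4-benzodioxin | CCOC1=COc2ccccc2O1 | intermediate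
5 | 1,4-benzodioxin-2(3H)-one | O=C1COc2ccccc2O1 | intermediate
6 | 7-iodo-1,4-benzodioxin-2(3H)-one (iodine para to the ring ether oxygen) | O=C1COc2ccc(I)cc2O1 | intermediate
7 | 3,4-bis(tert-butyldimethylsilyloxy)benzaldehyde | O=Cc1ccc(O[Si](C)(C)C(C)(C)C)c(O[Si](C)(C)C(C)(C)C)c1 | starting material
8 | lithium enolate of 6 (lithium 7-iodo-1,4-benzodioxin-2-olate) | [Li+].[O-]C1=COc2ccc(I)cc2O1 | intermediate
9 | lithium aldolate, lithium [3,4-bis(tert-butyldimethylsilyloxy)phenyl](7-iodo-2-oxo-2,3-dihydro-1,4-benzodioxin-3-yl)methanolate, diastereomer mixture | [Li+].[O-]C(c1ccc(O[Si](C)(C)C(C)(C)C)c(O[Si](C)(C)C(C)(C)C)c1)C1Oc2ccc(I)cc2OC1=O | intermediate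
10 | aldol acetate, [3,4-bis(tert-butyldimethylsilyloxy)phenyl](7-iodo-2-oxo-2,3-dihydro-1,4-benzodioxin-3-yl)methyl acetate, diastereomer mixture | CC(=O)OC(c1ccc(O[Si](C)(C)C(C)(C)C)c(O[Si](C)(C)C(C)(C)C)c1)C1Oc2ccc(I)cc2OC1=O | intermediate
11 | (Z)-3-[3,4-bis(tert-butyldimethylsilyloxy)benzylidene]-7-iodo-1,4-benzodioxin-2(3H)-one | Ic1ccc2c(c1)OC(=O)/C(=C/c1ccc(O[Si](C)(C)C(C)(C)C)c(O[Si](C)(C)C(C)(C)C)c1)O2 | intermediate
12 | sodium (R)-3-(3,4-dihydroxyphenyl)-2-hydroxypropanoate (sodium danshensu) | O[C@H](Cc1ccc(O)c(O)c1)C(=O)[O-].[Na+] | starting material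
13 | triisopropylsilyl (R)-3-[3,4-bis(triisopropylsilyloxy)phenyl]-2-hydroxypropanoate | O[C@H](Cc1ccc(O[Si](C(C)C)(C(C)C)C(C)C)c(O[Si](C(C)C)(C(C)C)C(C)C)c1)C(=O)O[Si](C(C)C)(C(C)C)C(C)C | intermediate
14 | acryloyl chloride | C=CC(=O)Cl | starting material
15 | triisopropylsilyl (R)-2-(acryloyloxy)-3-[3,4-bis(triisopropylsilyloxy)phenyl]propanoate | C=CC(=O)O[C@H](Cc1ccc(O[Si](C(C)C)(C(C)C)C(C)C)c(O[Si](C(C)C)(C(C)C)C(C)C)c1)C(=O)O[Si](C(C)C)(C(C)C)C(C)C | intermediate
16 | hexasilyl-protected target: triisopropylsilyl (R)-2-{[(E)-3-{(Z)-3-[3,4-bis(tert-butyldimethylsilyloxy)benzylidene]-2-oxo-2,3-dihydro-1,4-benzodioxin-7-yl}acryloyl]oxy}-3-[3,4-bis(triisopropylsilyloxy)phenyl]propanoate | O=C(/C=C/c1ccc2c(c1)OC(=O)/C(=C/c1ccc(O[Si](C)(C)C(C)(C)C)c(O[Si](C)(C)C(C)(C)C)c1)O2)O[C@H](Cc1ccc(O[Si](C(C)C)(C(C)C)C(C)C)c(O[Si](C(C)C)(C(C)C)C(C)C)c1)C(=O)O[Si](C(C)C)(C(C)C)C(C)C | intermediate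
17 | (R)-3-(3,4-dihydroxyphenyl)-2-{[(E)-3-{(Z)-3-(3,4-dihydroxybenzylidene)-2-oxo-2,3-dihydro-1,4-benzodioxin-7-yl}acryloyl]oxy}propanoic acid | O=C(/C=C/c1ccc2c(c1)OC(=O)/C(=C/c1ccc(O)c(O)c1)O2)O[C@H](Cc1ccc(O)c(O)c1)C(=O)O | target

**Step count and risks**

Total: 7 steps. Longest linear sequence: 5 steps (steps 1, 2, 3, 6, 7; 1 → 5 → 6 → 11 → 16 → 17).

The three steps most likely to fail:

Step 1. o-Benzoquinone is short-lived and can dimerise or react through its carbon diene before the ynol ether adds across the two oxygens. The fallback sets out from catechol 1 and comes back at lactone 5. Mono-O-alkylation of 1 (in excess) with ethyl bromoacetate and K2CO3 in acetone gives ethyl (2-hydroxyphenoxy)acetate F1. Lactonisation of this with TsOH in refluxing toluene, with loss of ethanol, gives 5.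

Step 3. The enolate of an aryl lactone can self-acylate or fragment, and the elimination may give E/Z mixtures. The fallback sets out from 6 and comes back at 11. Radical bromination at C3 (NBS, AIBN, PhCF3, 80 °C) gives 3-bromo-7-iodo-1,4-benzodioxin-2(3H)-one F2. Michaelis–Arbuzov reaction with P(OEt)3 at 110 °C gives diethyl (7-iodo-2-oxo-2,3-dihydro-1,4-benzodioxin-3-yl)phosphonate F3. Horner–Wadsworth–Emmons olefination of this with aldehyde 7 (LiCl, DBU, MeCN) gives 11.

Step 6. Amine base and heat may open the aryl lactone or erode the silyl groups during the Heck coupling. The fallback sets out from 11 and comes back at 16. Stille coupling of 11 with tributyl(vinyl)stannane (Pd(PPh3)4, toluene, 80 °C) gives (Z)-3-[3,4-bis(tert-butyldimethylsilyloxy)benzylidene]-7-vinyl-1,4-benzodioxin-2(3H)-one F4. Cross-metathesis of this styrene with acrylate 15 (second-generation Hoveyda–Grubbs catalyst, CH2Cl2, 40 °C) gives 16 as the E-alkene.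

**Further compounds**

F1 | step 1 | ethyl (2-hydroxyphenoxy)acetate | CCOC(=O)COc1ccccc1O
F2 | step 3 | 3-bromo-7-iodo-1,4-benzodioxin-2(3H)-one | O=C1Oc2cc(I)ccc2OC1Br
F3 | step 3 | diethyl (7-iodo-2-oxo-2,3-dihydro-1,4-benzodioxin-3-yl)phosphonate | CCOP(=O)(OCC)C1Oc2ccc(I)cc2OC1=O
F4 | step 6 | (Z)-3-[3,4-bis(tert-butyldimethylsilyloxy)benzylidene]-7-vinyl-1,4-benzodioxin-2(3H)-one | C=Cc1ccc2c(c1)OC(=O)/C(=C/c1ccc(O[Si](C)(C)C(C)(C)C)c(O[Si](C)(C)C(C)(C)C)c1)O2
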